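## Structural features

The target is one oxolane ring (O1, C2–C5) flanked by two arenes. C2 carries a 3,4-dihydroxyphenyl group, C3 a hydroxymethyl group, C4 is a fully substituted carbinol carbon bearing a hydroxyl and a 3,4-dimethoxybenzyl group, and C5 is a methylene. C2, C3 and C4 are contiguous stereocentres, all R. The aryl group, the hydroxymethyl group and the tertiary hydroxyl lie on one face, so C2/C3 are cis (the less stable arrangement) and the benzyl group at C4 stands alone on the other face. The free catechol is oxidation-prone. The C2–O1 bond is benzylic to a para-oxygenated arene and is therefore open to acid ionisation (epimerisation at C2) and to hydrogenolysis. At the aldehyde oxidation level C3 is α to a carbonyl and β to the C4 oxygen, which invites epimerisation and β-elimination. The real difficulty is the quaternary carbinol centre C4, which nothing can correct later, together with the cis C2–C3 bond beside it. The key step exploits that C2 is an aryl carbinol carbon joined through O1 and C5 to C4, while C3 carries a one-carbon oxygenated branch. C2 can therefore serve as an aryl oxocarbenium carbon and C3 as the α-carbon of an aldehyde enol, both held in one seven-membered enol acetal built on O1–C5–C4. C4 has no hydrogen, so the enol ether cannot migrate.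

## Logic of the disconnections

17 ⇒ 16. Three O–CH2Ph bonds are cut (two aryl, one tertiary alkyl). One kind of protecting group keeps the catechol and the tertiary hydroxyl masked to the end and comes off under neutral conditions. The demand is a hydrogenolysis that spares the benzylic C2–O1 ring bond.

16 ⇒ 15. The C3 hydroxymethyl group is taken back to a formyl group, the retron of the ring contraction. The forward reduction must be faster than epimerisation at C3 and β-elimination of the C4 oxygen, so it is placed in the same flask at −78 °C.

15 ⇒ 14. The C2–C3 bond is cut and the formyl oxygen is rejoined to C2, giving the seven-membered enol acetal. This removes the ring, one skeletal C–C bond and two stereocentres at once and leaves C4 as the only stereocentre. The forward step must give the kinetic cis C2/C3 product, must let C4 choose the enol face, and must ionise the acetal in preference to the tertiary allylic ether. The benzyl ether on the C4 oxygen is kept deliberately: it is small at oxygen, cannot migrate and does not participate. Both acetal epimers of 14 are usable.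

14 ⇒ 12 (through 13). The C6=C7 double bond is traced to a C–Se bond at the future C3. The usual entry to such enol acetals, double-bond migration from the 4,7-dihydro isomer, is impossible next to a quaternary carbon. A syn-elimination has only one direction open, because the quaternary neighbour has no hydrogen. The demand is an elimination toward an oxygen-bearing carbon under basic conditions.

12 ⇒ 10 + 11. The two acetal C–O bonds are cut, which makes the route convergent. The seven-membered acetal must be the only one that can form, so the tertiary oxygen has to be blocked beforehand.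

10 ⇒ 9 ⇒ 8. The two primary hydroxyls are taken back to a lactone and the C–Se bond is cut at the lactone α-carbon. The lactone separates the two primary oxygens from the tertiary one without extra protecting groups and activates the future C3. The enolate must be trapped before it expels the β-benzyloxy group.

8 ⇒ 7. The tertiary O–benzyl bond is cut. The forward step needs a benzylation of a hindered β-hydroxy lactone without alkoxide formation (retro-aldol and elimination risk).

7 ⇒ 5 (through 6). The lactone C–O bond is cut and the ring methylene is taken back to a carboxyl carbon masked as a dioxolanone. The hydride must reduce the acylal carbonyl and leave the free carboxylate.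

5 ⇒ 3 + 4. The C4–CH2Ar bond is cut, which places the quaternary carbinol carbon on a chiral-pool centre. Creating C4 by enantioselective dihydroxylation of a 1,1-disubstituted alkene would leave both the sense and the level of induction unsecured, because the two alkene substituents are both methylene-linked. Here the configuration follows from the starting acid. The demand is alkylation of the enolate anti to the tert-butyl group.

3 ⇒ 1 + 2. The acetal C–O bonds are cut. The R acid is needed and the cis acetal must be secured by crystallisation. All four carbons of 1 end in the target (C5, C4, C3 and the hydroxymethyl carbon).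

## Other disconnections considered

Alternative 1: The cut runs through the C4–O bond and the O1–C2 bond, tracing the tertiary carbinol to a π-allyl unit.
- Forward step: zerovalent palladium from Pd2(dba)3 with a chiral phosphoramidite would ionise the racemic vinyl carbonate A1 with loss of CO2. The freed primary alkoxide would add to 11, and the hemiacetal alkoxide would close onto the substituted π-allyl terminus to give the vinyl dioxolane A2 with C4 defined.
- In its favour: C4 is set by a catalyst from a racemate, with no stoichiometric chiral source, and the aldehyde is installed in the same operation. On how C4 is created this is the better answer than the chosen plan, which spends the less common enantiomer of a chiral-pool acid and an auxiliary aldehyde.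
- Against it here: A2 holds the acetal carbon on the tertiary oxygen, a bond the target lacks, and it forms neither the C2–C3 bond nor the oxolane. The vinyl group supplies C3 and the hydroxymethyl carbon only as an unfunctionalised alkene. A direct Lewis-acid closure from A2 would engage the terminal vinyl carbon and lead to a six-membered ring. The π-allyl terminus also carries two methylene substituents that the ligand must tell apart.
- Comparison: in structure the plans agree only on C4. In mechanism the alternative is a catalytic enantioselective ionisation–addition, while the chosen plan relays a stored centre. In step economy it reaches a C4-defined intermediate in about as many steps as the chosen plan needs for 7 (equal), but a separate cis-selective C2–C3 bond formation would still be required.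

Alternative 2: The cuts are the tertiary C4–O bond and the O1–C5 ring bond, leading back to the acyclic alkenol A3 with C2 and C3 in place.
- Forward step: VO(acac)2 and tert-butyl hydroperoxide would epoxidise the 1,1-disubstituted alkene under guidance of the C2 hydroxyl. The same hydroxyl would then open the epoxide at the methylene carbon to give the oxolane A4; fluoride would give A5 and hydrogenolysis 17.
- In its favour: the C2/C3 relationship is fixed beforehand by open-chain chemistry and is not exposed to a Lewis acid afterwards. The tertiary hydroxyl needs no protecting group, and the last hydrogenolysis concerns only two aryl benzyl ethers. On protecting-group count, ease of the last step and independence from a kinetic cis closure it is the better plan.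
- Against it here: the directing hydroxyl is homoallylic and the centre that must bias the epoxide face is the allylic C3, so the induction at C4 rests on an unsecured conformational preference. The closure must occur at the less substituted epoxide carbon with the epoxide C–C bond inside the forming ring (a 5-endo opening), whereas acid favours cleavage at the tertiary carbon (oxetane or 1,2-shift). The nucleophile is an electron-rich benzylic alcohol that can itself ionise.
- Comparison: structurally both plans finish all three centres in the ring-forming step (equal). Mechanistically the chosen plan uses an electronically matched cation–enol combination, the alternative an opening against the intrinsic regiochemistry of the epoxide. Step counts are comparable, since A3 needs a diastereoselective C2–C3 assembly of its own.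

Alternative 3: The cut is the exocyclic C3–CH2 bond, leaving a 2-aryl-4,5-dihydrofuran whose C4 oxygen carries the carbon as a (bromomethyl)dimethylsilyl ether, A6.
- Forward step: Bu3SnH would generate the silylmethyl radical, which closes 5-exo onto C3 of the enol ether. The benzylic C2 radical then takes hydrogen on the convex face of the cis-fused bicycle A7. Tamao oxidation would give A5 and hydrogenolysis 17.
- In its favour: the C3/C4 cis relationship is enforced by the tether and does not depend on a small difference between benzyloxy and benzyl, which is better secured than in the chosen plan. The tether doubles as protecting group for the tertiary oxygen, so the tertiary benzylation and its late hydrogenolysis disappear (also better). A6 could be reached from 7 in few steps, so the length would be equal or slightly shorter.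
- Against it here: C2 is set by one hydrogen-atom transfer to a nearly planar benzylic radical, and the required outcome puts the large aryl group on the concave face. The addition of a nucleophilic alkyl radical to an electron-rich enol ether is polarity-mismatched. The acid-labile enol ether must survive silylation of a hindered tertiary alcohol, and stoichiometric tin is needed.
- Comparison: in structure the alternative builds C3 and C2 in two events on a preformed ring, the chosen plan in one bond formation that also makes the ring. In mechanism the chosen plan has precedent for the cis C2–C3 outcome, the alternative relies on face-selective hydrogen transfer. Overall the alternative is stronger on C3/C4 and protecting groups, the chosen plan on C2/C3.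

Key step: step 9

Assumption: the selenium-bearing carbon in 9, 10, 12 and 13 and the acetal carbon in 12–14 are carried as epimer mixtures, since both centres become trigonal before or in step 9; 1, 2, 4 and 11 are taken as commercial.

## Route

Step 1
Reactants: 1 (R)-malic acid; 2 pivalaldehyde
Product: 3 2-[(2R,4R)-2-tert-butyl-5-oxo-1,3-dioxolan-4-yl]acetic acid (cis)
Conditions: TsOH·H2O (cat.), H2SO4 (cat.), pentane, reflux, azeotropic removal of H2O; crystallisation
Reagents that add atoms: none
Why: Acid-catalysed acetalisation of the α-hydroxy acid unit closes the five-membered dioxolanone in preference to the six-membered dioxanone; the cis isomer should predominate and is purified by crystallisation. The malic stereocentre is untouched, and the new acetal centre (2R) stores its configuration for step 2 (self-regeneration of stereocentres).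

Step 2
Reactants: 3 2-[(2R,4R)-2-tert-butyl-5-oxo-1,3-dioxolan-4-yl]acetic acid; 4 3,4-dimethoxybenzyl bromide
Product: 5 2-[(2R,4R)-2-tert-butyl-4-[(3,4-dimethoxyphenyl)methyl]-5-oxo-1,3-dioxolan-4-yl]acetic acid
Conditions: LiN(SiMe3)2 (2.1 equiv), THF, −78 °C; then 4, −78 → −30 °C; aq. HCl work-up
Reagents that add atoms: none
Why: Double deprotonation gives the carboxylate–ring enolate dianion, and diastereoselective enolate alkylation should occur on the face opposite the tert-butyl group. The benzyl group thus replaces the former hydrogen with net retention, fixing the future C4 as R.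

Step 3
Reactants: 5 2-[(2R,4R)-2-tert-butyl-4-[(3,4-dimethoxyphenyl)methyl]-5-oxo-1,3-dioxolan-4-yl]acetic acid
Product: 7 (4R)-4-[(3,4-dimethoxyphenyl)methyl]-4-hydroxyoxolan-2-one, via dihydroxy acid 6 (not isolated)
Conditions: NaBH4, EtOH, 0 → 40 °C; then 2 M HCl, rt
Reagents that add atoms: none
Why: Borohydride in ethanol should reduce the activated acylal-type carbonyl (directly or after ethanolysis to the α-hydroxy ester) and leave the carboxylate salt, releasing pivalaldehyde as neopentyl alcohol. Acidification then closes the γ-lactone onto the new primary hydroxyl, so the tertiary hydroxyl is the only free OH; the stereocentre is not involved.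

Step 4
Reactants: 7 (4R)-4-[(3,4-dimethoxyphenyl)methyl]-4-hydroxyoxolan-2-one
Product: 8 (4R)-4-(benzyloxy)-4-[(3,4-dimethoxyphenyl)methyl]oxolan-2-one
Conditions: 2-benzyloxy-1-methylpyridinium triflate, MgO, PhCF3, 83 °C
Reagents that add atoms: 2-benzyloxy-1-methylpyridinium trifluoromethanesulfonate, C[n+]1ccccc1OCc1ccccc1.[O-]S(=O)(=O)C(F)(F)F
Why: Thermal benzyl transfer from the 2-benzyloxypyridinium salt under MgO-buffered, essentially neutral conditions benzylates hindered tertiary alcohols and base-sensitive β-hydroxy esters. No alkoxide is formed, so retro-aldol opening and β-elimination of the β-hydroxy lactone are avoided.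

Step 5
Reactants: 8 (4R)-4-(benzyloxy)-4-[(3,4-dimethoxyphenyl)methyl]oxolan-2-one
Product: 9 (4S)-4-(benzyloxy)-4-[(3,4-dimethoxyphenyl)methyl]-3-(phenylselanyl)oxolan-2-one (C3 epimers)
Conditions: LiN(SiMe3)2, THF, −78 °C; PhSeBr, −78 °C; AcOH quench
Reagents that add atoms: benzeneselenenyl bromide, Br[Se]c1ccccc1
Why: α-Selenenylation of a lactone lithium enolate; the enolate is kept at −78 °C and trapped at once by the fast electrophile so that expulsion of the β-benzyloxy group does not compete. The new C3 centre forms as a mixture and is erased in step 8 (the descriptor at C4 changes only because selenium alters the priorities).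

Step 6
Reactants: 9 (4S)-4-(benzyloxy)-4-[(3,4-dimethoxyphenyl)methyl]-3-(phenylselanyl)oxolan-2-one
Product: 10 (3S)-3-(benzyloxy)-3-[(3,4-dimethoxyphenyl)methyl]-2-(phenylselanyl)butane-1,4-diol (C2 epimers)
Conditions: LiAlH4, THF, 0 °C
Reagents that add atoms: none
Why: Hydride reduction of the lactone to the 1,4-diol; the alkyl aryl selenide is stable to LiAlH4 at 0 °C. The benzyl ether cannot migrate, so the two primary hydroxyls are free and the tertiary oxygen stays masked.

Step 7
Reactants: 10 (3S)-3-(benzyloxy)-3-[(3,4-dimethoxyphenyl)methyl]-2-(phenylselanyl)butane-1,4-diol; 11 3,4-bis(benzyloxy)benzaldehyde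
Product: 12 (5S)-2-[3,4-bis(benzyloxy)phenyl]-5-(benzyloxy)-5-[(3,4-dimethoxyphenyl)methyl]-6-(phenylselanyl)-1,3-dioxepane (C2 and C6 epimers)
Conditions: PPTS (cat.), benzene, reflux, azeotropic removal of H2O
Reagents that add atoms: none
Why: Acid-catalysed acetalisation with removal of water; with the tertiary oxygen blocked only the seven-membered 1,3-dioxepane can form, and the fully substituted ring carbon helps closure (gem-disubstituent effect). The acetal carbon forms as a mixture, which is harmless because it becomes planar in step 9.

Step 8
Reactants: 12 (5S)-2-[3,4-bis(benzyloxy)phenyl]-5-(benzyloxy)-5-[(3,4-dimethoxyphenyl)methyl]-6-(phenylselanyl)-1,3-dioxepane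
Product: 14 (5R)-2-[3,4-bis(benzyloxy)phenyl]-5-(benzyloxy)-5-[(3,4-dimethoxyphenyl)methyl]-4,5-dihydro-1,3-dioxepine (C2 epimers), via selenoxide 13 (not isolated)
Conditions: mCPBA, CH2Cl2, −78 °C; then i-Pr2NH, toluene, 80 °C
Reagents that add atoms: none
Why: The selenide is oxidised to the selenoxide at −78 °C, faster than any oxidation of the arenes, and thermal syn-elimination follows. The quaternary neighbour has no hydrogen, so the only β-hydrogens are on the OCH2 carbon and the double bond can form only as the ring-cis enol ether. The amine traps benzeneselenenic acid and keeps the acid-labile enol acetal basic.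

Step 9
Reactants: 14 (5R)-2-[3,4-bis(benzyloxy)phenyl]-5-(benzyloxy)-5-[(3,4-dimethoxyphenyl)methyl]-4,5-dihydro-1,3-dioxepine
Product: 16 {(2R,3R,4R)-2-[3,4-bis(benzyloxy)phenyl]-4-(benzyloxy)-4-[(3,4-dimethoxyphenyl)methyl]oxolan-3-yl}methanol, via oxolane-3-carbaldehyde 15 (not isolated)
Conditions: Me3SiOTf (0.1 equiv), 2,6-di-tert-butyl-4-methylpyridine (0.05 equiv), CH2Cl2, −78 °C; then i-Bu2AlH, −78 °C; aq. potassium sodium tartrate
Reagents that add atoms: none
Why: Me3SiOTf binds the enol-ether oxygen of 14 (the future formyl oxygen) and cleaves its bond to the acetal carbon (future C2), giving an aryl-stabilised oxocarbenium ion on the future O1 and, tethered through C5 and C4, a (Z)-silyl enol ether of the aldehyde; C–C recombination between the enol carbon (C3) and C2 should give 15 and return the silyl triflate. The closest known reaction type is the Lewis-acid ring contraction of 4,5-dihydro-1,3-dioxepines to cis-2,3-disubstituted oxolane-3-carbaldehydes, a Petasis–Ferrier-type 1,3 oxygen-to-carbon shift that amounts to an intramolecular Mukaiyama-type aldol addition to an oxocarbenium ion. The oxolane closes in the 5-(enolexo)-endo-trig mode, with both atoms of the C=O+ unit inside the ring and the enol C=C outside it, which is accessible for a cationic acceptor. C2 is set relative to C3 by the compact synclinal transition state of the tethered ion pair, which gives the kinetic cis product typical of this rearrangement at −78 °C. C3 is set relative to C4 by the fully substituted C4: the C4–C5 bond must stand over the attacked enol face, the oxygen substituent takes the in-plane inside position next to the cis silyloxy group (less allylic 1,3-strain than CH2Ar and a C–O bond orthogonal to the enol π system) and the benzyl group lies anti to the forming bond, so the formyl carbon ends cis to the C4 oxygen. Both acetal epimers converge because C2 is planar in the ion pair, and the enol ether cannot move because C4 has no hydrogen. The selectivities needed are acetal ionisation over ionisation of the tertiary allylic benzyl ether (the aryl acetal is much the more labile site and the hindered pyridine removes protic acid), carbon over oxygen recombination (the latter only regenerates 14) and retention of the kinetic product, which is why the epimerisable β-benzyloxy aldehyde 15 is reduced by i-Bu2AlH at −78 °C in the same flask before warming.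

Step 10
Reactants: 16 {(2R,3R,4R)-2-[3,4-bis(benzyloxy)phenyl]-4-(benzyloxy)-4-[(3,4-dimethoxyphenyl)methyl]oxolan-3-yl}methanol
Product: 17 (3R,4R,5R)-5-(3,4-dihydroxyphenyl)-3-[(3,4-dimethoxyphenyl)methyl]-4-(hydroxymethyl)oxolan-3-ol
Conditions: H2 (1 atm), Pd(OH)2/C, EtOAc/EtOH, rt
Reagents that add atoms: none
Why: Catalytic hydrogenolysis should remove the two aryl benzyl ethers quickly and the tertiary alkyl benzyl ether more slowly, under neutral, acid-free conditions chosen to spare the benzylic C2–O1 bond. No stereocentre is touched.

## Compound list

1 | (R)-malic acid, (2R)-2-hydroxybutanedioic acid | O[C@H](CC(O)=O)C(O)=O | starting material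
2 | pivalaldehyde (2,2-dimethylpropanal) | CC(C)(C)C=O | starting material
3 | 2-[(2R,4R)-2-tert-butyl-5-oxo-1,3-dioxolan-4-yl]acetic acid (cis) | CC(C)(C)[C@@H]1O[C@H](CC(O)=O)C(=O)O1 | intermediate
4 | 3,4-dimethoxybenzyl bromide, 4-(bromomethyl)-1,2-dimethoxybenzene | COc1ccc(CBr)cc1OC | starting material
5 | 2-[(2R,4R)-2-tert-butyl-4-[(3,4-dimethoxyphenyl)methyl]-5-oxo-1,3-dioxolan-4-yl]acetic acid | CC(C)(C)[C@@H]1O[C@](Cc2ccc(OC)c(OC)c2)(CC(O)=O)C(=O)O1 | intermediate
6 | (3R)-3-[(3,4-dimethoxyphenyl)methyl]-3,4-dihydroxybutanoic acid | COc1ccc(C[C@](O)(CO)CC(O)=O)cc1OC | intermediate (not isolated)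
7 | (4R)-4-[(3,4-dimethoxyphenyl)methyl]-4-hydroxyoxolan-2-one | COc1ccc(C[C@]2(O)COC(=O)C2)cc1OC | intermediate
8 | (4R)-4-(benzyloxy)-4-[(3,4-dimethoxyphenyl)methyl]oxolan-2-one | COc1ccc(C[C@]2(OCc3ccccc3)COC(=O)C2)cc1OC | intermediate
9 | (4S)-4-(benzyloxy)-4-[(3,4-dimethoxyphenyl)methyl]-3-(phenylselanyl)oxolan-2-one (C3 epimers) | COc1ccc(C[C@]2(OCc3ccccc3)COC(=O)C2[Se]c2ccccc2)cc1OC | intermediate
10 | (3S)-3-(benzyloxy)-3-[(3,4-dimethoxyphenyl)methyl]-2-(phenylselanyl)butane-1,4-diol (C2 epimers) | COc1ccc(C[C@@](CO)(OCc2ccccc2)C(CO)[Se]c2ccccc2)cc1OC | intermediate
11 | 3,4-bis(benzyloxy)benzaldehyde | O=Cc1ccc(OCc2ccccc2)c(OCc2ccccc2)c1 | starting material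
12 | (5S)-2-[3,4-bis(benzyloxy)phenyl]-5-(benzyloxy)-5-[(3,4-dimethoxyphenyl)methyl]-6-(phenylselanyl)-1,3-dioxepane (C2 and C6 epimers) | COc1ccc(C[C@]2(OCc3ccccc3)COC(c3ccc(OCc4ccccc4)c(OCc4ccccc4)c3)OCC2[Se]c2ccccc2)cc1OC | intermediate
13 | (5S)-6-(benzeneseleninyl)-2-[3,4-bis(benzyloxy)phenyl]-5-(benzyloxy)-5-[(3,4-dimethoxyphenyl)methyl]-1,3-dioxepane (selenoxide) | COc1ccc(C[C@]2(OCc3ccccc3)COC(c3ccc(OCc4ccccc4)c(OCc4ccccc4)c3)OCC2[Se](=O)c2ccccc2)cc1OC | intermediate (not isolated)
14 | (5R)-2-[3,4-bis(benzyloxy)phenyl]-5-(benzyloxy)-5-[(3,4-dimethoxyphenyl)methyl]-4,5-dihydro-1,3-dioxepine (C2 epimers) | COc1ccc(C[C@]2(OCc3ccccc3)COC(c3ccc(OCc4ccccc4)c(OCc4ccccc4)c3)OC=C2)cc1OC | intermediate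
15 | (2R,3R,4R)-2-[3,4-bis(benzyloxy)phenyl]-4-(benzyloxy)-4-[(3,4-dimethoxyphenyl)methyl]oxolane-3-carbaldehyde | COc1ccc(C[C@]2(OCc3ccccc3)CO[C@@H](c3ccc(OCc4ccccc4)c(OCc4ccccc4)c3)[C@H]2C=O)cc1OC | intermediate (not isolated)
16 | {(2R,3R,4R)-2-[3,4-bis(benzyloxy)phenyl]-4-(benzyloxy)-4-[(3,4-dimethoxyphenyl)methyl]oxolan-3-yl}methanol | COc1ccc(C[C@]2(OCc3ccccc3)CO[C@@H](c3ccc(OCc4ccccc4)c(OCc4ccccc4)c3)[C@H]2CO)cc1OC | intermediate
17 | (3R,4R,5R)-5-(3,4-dihydroxyphenyl)-3-[(3,4-dimethoxyphenyl)methyl]-4-(hydroxymethyl)oxolan-3-ol | COc1ccc(C[C@]2(O)CO[C@@H](c3ccc(O)c(O)c3)[C@H]2CO)cc1OC | target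

## Step count and least certain steps

Total step count: 10. Longest linear sequence: 10 steps (1 → 17); 2, 4 and 11 enter at steps 1, 2 and 7.

Step 9 (key step). The most likely failure is loss of kinetic control: the electron-rich benzylic C2 centre can re-ionise under the Lewis acid and drift to the 2,3-trans series. Competing ionisation of the tertiary allylic benzyloxy group and weak facial discrimination by C4 (benzyloxy and benzyl differ little in size) are also possible.

Step 8. The syn-elimination has to run toward an oxygen-bearing carbon and may be slow, which would allow re-addition of selenenic acid to the enol ether or seleno-Pummerer-type decomposition. The fallback replaces it by a base-induced anti-elimination of a bromide and sets out from 8. Silyl ketene acetal formation (LiN(SiMe3)2, Me3SiCl, −78 °C) and N-bromosuccinimide give the α-bromo lactone F1. Reduction with i-Bu2AlH and a cold acidic quench gives the bromo diol F2, and acetalisation with 11 as in step 7 gives the 6-bromo-1,3-dioxepane F3. Dehydrobromination with t-BuOK in DMSO, again possible in one direction only, returns to the route at 14.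

Step 4. Benzyl transfer to the hindered tertiary carbinol may be incomplete, with competing C-benzylation of the electron-rich dimethoxyphenyl ring. The fallback forms the ether reductively and sets out from 7. Silylation (Me3SiCl, imidazole) gives the trimethylsilyl ether F4, and reductive etherification with benzaldehyde, Et3SiH and catalytic Me3SiOTf at −78 °C returns to the route at 8.

Step 5. The lactone enolate may expel benzyloxide (E1cB), which would give an achiral butenolide and destroy C4. The fallback carries the carbinol as its alkoxide, which is no leaving group, and sets out from 7. The dianion (LiN(i-Pr)2, 2.2 equiv, THF, −78 °C) is selenenylated with PhSeBr to give the α-seleno hydroxy lactone F5. Benzyl transfer with the pyridinium salt of step 4 returns to the route at 9.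

Step 10. Slow cleavage of the hindered tertiary benzyl ether may force long exposure and allow hydrogenolytic opening of the benzylic C2–O1 bond. The fallback changes the mechanism to single-electron debenzylation: 16 is treated with lithium 4,4′-di-tert-butylbiphenylide in THF at −78 °C. The benzyl phenyl rings accept electrons more readily than the dialkoxyaryl ring on C2, and the route is rejoined at 17 without any new compound.

## Further compounds

F1 | step 8 | (4S)-4-(benzyloxy)-3-bromo-4-[(3,4-dimethoxyphenyl)methyl]oxolan-2-one (C3 epimers) | COc1ccc(C[C@]2(OCc3ccccc3)COC(=O)C2Br)cc1OC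
F2 | step 8 | (3S)-3-(benzyloxy)-2-bromo-3-[(3,4-dimethoxyphenyl)methyl]butane-1,4-diol (C2 epimers) | COc1ccc(C[C@@](CO)(OCc2ccccc2)C(Br)CO)cc1OC
F3 | step 8 | (5S)-2-[3,4-bis(benzyloxy)phenyl]-5-(benzyloxy)-6-bromo-5-[(3,4-dimethoxyphenyl)methyl]-1,3-dioxepane (C2 and C6 epimers) | COc1ccc(C[C@]2(OCc3ccccc3)COC(c3ccc(OCc4ccccc4)c(OCc4ccccc4)c3)OCC2Br)cc1OC
F4 | step 4 | (4R)-4-[(3,4-dimethoxyphenyl)methyl]-4-[(trimethylsilyl)oxy]oxolan-2-one | COc1ccc(C[C@]2(O[Si](C)(C)C)COC(=O)C2)cc1OC
F5 | step 5 | (4S)-4-[(3,4-dimethoxyphenyl)methyl]-4-hydroxy-3-(phenylselanyl)oxolan-2-one (C3 epimers) | COc1ccc(C[C@]2(O)COC(=O)C2[Se]c2ccccc2)cc1OC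
F0 | step 10 | none | none
A1 | alternative 1 | rac-4-[(3,4-dimethoxyphenyl)methyl]-4-ethenyl-1,3-dioxolan-2-one (racemic) | C=CC1(Cc2ccc(OC)c(OC)c2)COC(=O)O1
A2 | alternative 1 | (4R)-2-[3,4-bis(benzyloxy)phenyl]-4-[(3,4-dimethoxyphenyl)methyl]-4-ethenyl-1,3-dioxolane (acetal epimers) | C=C[C@]1(Cc2ccc(OC)c(OC)c2)COC(c2ccc(OCc3ccccc3)c(OCc3ccccc3)c2)O1
A3 | alternative 2 | (1R,2R)-1-[3,4-bis(benzyloxy)phenyl]-2-({[tert-butyl(dimethyl)silyl]oxy}methyl)-3-[(3,4-dimethoxyphenyl)methyl]but-3-en-1-ol | C=C(Cc1ccc(OC)c(OC)c1)[C@H](CO[Si](C)(C)C(C)(C)C)[C@@H](O)c1ccc(OCc2ccccc2)c(OCc2ccccc2)c1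
A4 | alternative 2 | (3R,4R,5R)-5-[3,4-bis(benzyloxy)phenyl]-4-({[tert-butyl(dimethyl)silyl]oxy}methyl)-3-[(3,4-dimethoxyphenyl)methyl]oxolan-3-ol | COc1ccc(C[C@]2(O)CO[C@@H](c3ccc(OCc4ccccc4)c(OCc4ccccc4)c3)[C@H]2CO[Si](C)(C)C(C)(C)C)cc1OC
A5 | alternative 2 | (3R,4R,5R)-5-[3,4-bis(benzyloxy)phenyl]-3-[(3,4-dimethoxyphenyl)methyl]-4-(hydroxymethyl)oxolan-3-ol | COc1ccc(C[C@]2(O)CO[C@@H](c3ccc(OCc4ccccc4)c(OCc4ccccc4)c3)[C@H]2CO)cc1OC
A6 | alternative 3 | (3R)-5-[3,4-bis(benzyloxy)phenyl]-3-{[(bromomethyl)dimethylsilyl]oxy}-3-[(3,4-dimethoxyphenyl)methyl]-2,3-dihydrofuran | COc1ccc(C[C@]2(O[Si](C)(C)CBr)COC(c3ccc(OCc4ccccc4)c(OCc4ccccc4)c3)=C2)cc1OC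
A7 | alternative 3 | cis-fused 2,2-dimethyl-1,2-oxasilolane–oxolane bicycle, (2R,3R,4R) in oxolane numbering, with the C2 3,4-bis(benzyloxy)phenyl group cis to the C3 methylene and C4 carrying the 3,4-dimethoxybenzyl group | COc1ccc(C[C@]2(O6)CO[C@@H](c3ccc(OCc4ccccc4)c(OCc4ccccc4)c3)[C@H]2C[Si]6(C)C)cc1OC
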